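Ring A is cut at C2–C3 and C9=C10: its C2–C1(=O)–C10(Me) unit is a butan-2-one skeleton bridging the β-carbon C3 and the formyl carbon C9 of a ring B cyclohexenecarbaldehyde. A single amine-catalysed decarboxylative Michael–aldol annulation with 3-oxopentanoic acid thus closes ring A, makes both bonds and sets C3 (anti to the C4 methyl) and C8 (cis fusion, enforced by allylic strain from C12 on the exocyclic C7=C11 alkene). The precursor is ring B dienal 18: C4 methyl, C5 oxygen as a silyl ether (an acetate there would be expelled towards an arene), and the E-configured C7=C11 alkene, fixed earlier by syn-carbopalladation of an alkyne.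

Key step: step 11

Remark: atom labels follow the target (C1 CHOAc next to C10; C2 CH2; C3 and C8 ring fusion; C4 CHMe; C5 CHOAc; C6 CH2; C7=C11 exocyclic alkene with methyl C12 and CH2O C13 on C11; C9=C10 alkene; ring A = C1–C2–C3–C8–C9–C10, ring B = C3–C4–C5–C6–C7–C8); compounds 1, 2, 6, 13, 19 and all reagents are assumed to be commercial, and the labile aldehydes 5 and 12 are used crude.

Step 1
Reactants: 1 tert-butyldimethyl(prop-2-yn-1-yloxy)silane; 2 oxirane
Product: 4 5-[(tert-butyldimethylsilyl)oxy]pent-3-yn-1-ol, via lithium acetylide 3 (not isolated)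
Conditions: n-BuLi, THF, −78 °C; BF3·OEt2; 2, −78 °C; aq NH4Cl
Reagents that add atoms: none
Why: The lithium acetylide opens the BF3-activated epoxide at carbon (epoxide alkynylation), a standard route to a homopropargylic alcohol; no stereocentre is formed.

Step 2
Reactants: 4 5-[(tert-butyldimethylsilyl)oxy]pent-3-yn-1-ol
Product: 5 5-[(tert-butyldimethylsilyl)oxy]pent-3-ynal
Conditions: Dess–Martin periodinane, CH2Cl2, 0 °C; used crude at once
Reagents that add atoms: none
Why: Dess–Martin oxidation is fast and close to neutral, so the β,γ-alkynyl aldehyde should be obtained without isomerization to the allenyl aldehyde provided it is not chromatographed.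

Step 3
Reactants: 5 5-[(tert-butyldimethylsilyl)oxy]pent-3-ynal; 6 cis-but-2-ene
Product: 9 (3R,4R)-8-[(tert-butyldimethylsilyl)oxy]-3-methyloct-1-en-6-yn-4-ol, via (Z)-but-2-enylpotassium 7 (not isolated), via (Z)-crotyldiisopinocampheylborane 8 (not isolated)
Conditions: 6, KOt-Bu, n-BuLi, THF, −78 → −45 °C; (−)-Ipc2BOMe (from (+)-α-pinene), −78 °C; BF3·OEt2; 5, −78 °C; then NaOH, H2O2, rt
Reagents that add atoms: none
Why: Brown crotylboration: the (Z)-crotylborane reacts through a closed chair transition state to give the syn relationship of the C4 methyl and C5 hydroxyl groups, and the isopinocampheyl groups from (+)-α-pinene select the aldehyde face that leads to the (R)-carbinol, so C4 and C5 are both set here.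

Step 4
Reactants: 9 (3R,4R)-8-[(tert-butyldimethylsilyl)oxy]-3-methyloct-1-en-6-yn-4-ol
Product: 10 (3R,4R)-8-[(tert-butyldimethylsilyl)oxy]-3-methyl-4-[(triethylsilyl)oxy]oct-1-en-6-yne
Conditions: Et3SiCl, imidazole, CH2Cl2, 0 °C → rt
Reagents that add atoms: chlorotriethylsilane, CC[Si](Cl)(CC)CC
Why: Standard silylation of a secondary alcohol; the triethylsilyl ether is a poor leaving group at C5 and can later be cleaved in the presence of the primary tert-butyldimethylsilyl ether.

Step 5
Reactants: 10 (3R,4R)-8-[(tert-butyldimethylsilyl)oxy]-3-methyl-4-[(triethylsilyl)oxy]oct-1-en-6-yne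
Product: 12 (2S,3R)-7-[(tert-butyldimethylsilyl)oxy]-2-methyl-3-[(triethylsilyl)oxy]hept-5-ynal, via ozonide 11 (not isolated)
Conditions: O3, CH2Cl2, −78 °C (Sudan Red 7B as indicator); then PPh3, −78 °C → rt; used crude
Reagents that add atoms: ozone, [O-][O+]=O
Why: Ozonolysis with reductive work-up cleaves the terminal alkene, which reacts with ozone far faster than the internal alkyne, and the neutral work-up should leave the α-stereocentre C4 of the crude aldehyde intact.

Step 6
Reactants: 12 (2S,3R)-7-[(tert-butyldimethylsilyl)oxy]-2-methyl-3-[(triethylsilyl)oxy]hept-5-ynal; 13 ethyl (triphenylphosphoranylidene)acetate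
Product: 15 ethyl (2Z,4R,5R)-2-bromo-9-[(tert-butyldimethylsilyl)oxy]-4-methyl-5-[(triethylsilyl)oxy]non-2-en-7-ynoate, via bromo ylide 14 (not isolated)
Conditions: 13, NBS, CH2Cl2, −20 °C; then 12, −20 °C → rt
Reagents that add atoms: N-bromosuccinimide, O=C1CCC(=O)N1Br
Why: Wittig olefination with the stabilized α-bromo ylide formed in situ places the ester trans and bromine cis to the C4 chain ((Z)-alkene), the geometry that the ring closure needs, and is mild enough not to epimerize C4.

Step 7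
Reactants: 15 ethyl (2Z,4R,5R)-2-bromo-9-[(tert-butyldimethylsilyl)oxy]-4-methyl-5-[(triethylsilyl)oxy]non-2-en-7-ynoate
Product: 16 ethyl (3R,4R,6E)-6-{1-[(tert-butyldimethylsilyl)oxy]propan-2-ylidene}-3-methyl-4-[(triethylsilyl)oxy]cyclohex-1-ene-1-carboxylate
Conditions: Pd(PPh3)4 (10 mol%), MeB(OH)2, K2CO3, 1,4-dioxane–H2O, 85 °C
Reagents that add atoms: methylboronic acid, CB(O)O
Why: Cyclocarbopalladation–Suzuki–Miyaura cascade: zerovalent palladium inserts into the C8–Br bond, the C7≡C11 alkyne inserts in a 6-exo-dig syn fashion and the alkenylpalladium is methylated with retention, so C8 and methyl C12 end up cis on the C7=C11 bond ((E)-alkene of the target) by the mechanism itself.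

Step 8
Reactants: 16 ethyl (3R,4R,6E)-6-{1-[(tert-butyldimethylsilyl)oxy]propan-2-ylidene}-3-methyl-4-[(triethylsilyl)oxy]cyclohex-1-ene-1-carboxylate
Product: 17 [(3R,4R,6E)-6-{1-[(tert-butyldimethylsilyl)oxy]propan-2-ylidene}-3-methyl-4-[(triethylsilyl)oxy]cyclohex-1-en-1-yl]methanol
Conditions: i-Bu2AlH, CH2Cl2, −78 °C; aq potassium sodium tartrate
Reagents that add atoms: none
Why: DIBAL-H reduces the conjugated ester to the allylic alcohol by 1,2-reduction without touching the silyl ethers or the alkenes.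

Step 9
Reactants: 17 [(3R,4R,6E)-6-{1-[(tert-butyldimethylsilyl)oxy]propan-2-ylidene}-3-methyl-4-[(triethylsilyl)oxy]cyclohex-1-en-1-yl]methanol
Product: 18 (3R,4R,6E)-6-{1-[(tert-butyldimethylsilyl)oxy]propan-2-ylidene}-3-methyl-4-[(triethylsilyl)oxy]cyclohex-1-ene-1-carbaldehyde (ring B dienal)
Conditions: MnO2, CH2Cl2, rt
Reagents that add atoms: none
Why: MnO2 oxidizes only the allylic alcohol and does so under neutral conditions, so the γ-stereocentre C4 and the alkene geometry of the dienal are not disturbed.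

Step 10
Reactants: 19 methyl 3-oxopentanoate
Product: 21 3-oxopentanoic acid, via sodium 3-oxopentanoate 20 (not isolated)
Conditions: NaOH, H2O, 0 °C → rt; then HCl (aq), 0 °C, Et2O extraction; used at once
Reagents that add atoms: sodium hydroxide, [Na+].[OH-]
Why: Ester saponification in the cold followed by cold acidification gives the β-keto acid, which decarboxylates only on warming and is therefore used fresh.

Step 11
Reactants: 18 ring B dienal; 21 3-oxopentanoic acid
Product: 24 (4aS,5E,7R,8R,8aS)-5-{1-[(tert-butyldimethylsilyl)oxy]propan-2-ylidene}-3,8-dimethyl-7-[(triethylsilyl)oxy]-4a,5,6,7,8,8a-hexahydronaphthalen-2(1H)-one, via Michael adduct 22 (not isolated), via keto aldehyde 23 (not isolated)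
Conditions: pyrrolidine (30 mol%), AcOH (30 mol%), 21 (3 equiv, in portions), CHCl3, 0 °C → rt
Reagents that add atoms: none
Why: Pyrrolidine condenses with the C9 aldehyde to an unsaturated iminium ion, the enol of 21 adds through C2 to C3, adduct 22 loses CO2 to leave ethyl ketone 23, and the C10 enamine or enol of that ketone attacks C9 and eliminates amine or water to form the C9=C10 bond of enone 24. The closest known reaction type is the amine-catalysed decarboxylative Michael–aldol condensation of β-keto acids or esters with enals, a Robinson-type [3+3] annulation to cyclohexenones. Ring A closes in a 6-(enolendo)-exo-trig aldol step, because the enol double bond C1=C10 lies inside the new ring and the C9 carbonyl or iminium bond outside it. C3 is controlled by C4: with the C4 methyl pseudo-equatorial on the ring B half-chair the nucleophile adds to the opposite face of C3, which gives the trans (diequatorial) C2/methyl arrangement. C8 is set by reversible protonation (α to the aldehyde in 23, γ to the ketone in 24): allylic 1,3-strain with methyl C12 forces the C8–C9 bond axial on ring B, cis to the equatorial C3–C2 bond, hence the cis fusion. The step needs 1,4- rather than 1,2-attack (favoured by iminium activation and the soft, reversibly adding keto acid), the C3 face selectivity and cis fusion just described, and an intact C4–C5 unit, which the poor leaving-group ability of the C5 silyl ether protects against elimination through the dienamine.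

Step 12
Reactants: 24 (4aS,5E,7R,8R,8aS)-5-{1-[(tert-butyldimethylsilyl)oxy]propan-2-ylidene}-3,8-dimethyl-7-[(triethylsilyl)oxy]-4a,5,6,7,8,8a-hexahydronaphthalen-2(1H)-one
Product: 25 (4aS,5E,7R,8R,8aS)-5-{1-[(tert-butyldimethylsilyl)oxy]propan-2-ylidene}-7-hydroxy-3,8-dimethyl-4a,5,6,7,8,8a-hexahydronaphthalen-2(1H)-one
Conditions: PPTS, MeOH–CH2Cl2, 0 °C
Reagents that add atoms: none
Why: Acid-catalysed methanolysis cleaves the secondary triethylsilyl ether much faster than the primary tert-butyldimethylsilyl ether, and is run on the enone, before any acid-sensitive allylic alcohol is present.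

Step 13
Reactants: 25 (4aS,5E,7R,8R,8aS)-5-{1-[(tert-butyldimethylsilyl)oxy]propan-2-ylidene}-7-hydroxy-3,8-dimethyl-4a,5,6,7,8,8a-hexahydronaphthalen-2(1H)-one
Product: 26 (2R,4aS,5E,7R,8R,8aS)-5-{1-[(tert-butyldimethylsilyl)oxy]propan-2-ylidene}-3,8-dimethyl-1,2,4a,5,6,7,8,8a-octahydronaphthalene-2,7-diol
Conditions: NaBH4, CeCl3·7H2O, MeOH, −78 °C
Reagents that add atoms: none
Why: Luche reduction gives 1,2-reduction of the enone, and hydride should reach C1 from the convex face of the cis-fused bicycle (the face of the two ring-fusion hydrogens), because the other face is blocked by the axial C3–C4 bond, which gives the (R)-carbinol with the hydroxyl cis to that bond.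

Step 14
Reactants: 26 (2R,4aS,5E,7R,8R,8aS)-5-{1-[(tert-butyldimethylsilyl)oxy]propan-2-ylidene}-3,8-dimethyl-1,2,4a,5,6,7,8,8a-octahydronaphthalene-2,7-diol
Product: 27 (2R,4aS,5E,7R,8R,8aS)-5-{1-[(tert-butyldimethylsilyl)oxy]propan-2-ylidene}-3,8-dimethyl-1,2,4a,5,6,7,8,8a-octahydronaphthalene-2,7-diyl diacetate
Conditions: Ac2O, pyridine, DMAP (cat.), CH2Cl2, rt
Reagents that add atoms: acetic anhydride, CC(=O)OC(C)=O
Why: DMAP-catalysed acylation converts both secondary alcohols into acetates with retention of configuration.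

Step 15
Reactants: 27 (2R,4aS,5E,7R,8R,8aS)-5-{1-[(tert-butyldimethylsilyl)oxy]propan-2-ylidene}-3,8-dimethyl-1,2,4a,5,6,7,8,8a-octahydronaphthalene-2,7-diyl diacetate
Product: 28 (2R,4aS,5E,7R,8R,8aS)-5-(1-hydroxypropan-2-ylidene)-3,8-dimethyl-1,2,4a,5,6,7,8,8a-octahydronaphthalene-2,7-diyl diacetate
Conditions: HF·pyridine, pyridine, THF, 0 °C → rt
Reagents that add atoms: none
Why: Pyridine-buffered HF·pyridine removes the primary allylic silyl ether by Si–F bond formation without cleaving or shifting the acetates.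

Step 16
Reactants: 28 (2R,4aS,5E,7R,8R,8aS)-5-(1-hydroxypropan-2-ylidene)-3,8-dimethyl-1,2,4a,5,6,7,8,8a-octahydronaphthalene-2,7-diyl diacetate
Product: 29 (2R,4aS,5E,7R,8R,8aS)-5-[1-(formyloxy)propan-2-ylidene]-3,8-dimethyl-1,2,4a,5,6,7,8,8a-octahydronaphthalene-2,7-diyl diacetate (target)
Conditions: HCO2CH2CF3, THF, 65 °C
Reagents that add atoms: 2,2,2-trifluoroethyl formate, O=COCC(F)(F)F
Why: Transesterification with the activated formate formylates the primary allylic alcohol under neutral conditions, so the acetates are not exchanged.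

Compound list
1 | tert-butyldimethyl(prop-2-yn-1-yloxy)silane | C#CCO[Si](C)(C)C(C)(C)C | starting material
2 | oxirane | C1CO1 | starting material
3 | {3-[(tert-butyldimethylsilyl)oxy]prop-1-yn-1-yl}lithium | [Li]C#CCO[Si](C)(C)C(C)(C)C | intermediate (not isolated)
4 | 5-[(tert-butyldimethylsilyl)oxy]pent-3-yn-1-ol | OCCC#CCO[Si](C)(C)C(C)(C)C | intermediate
5 | 5-[(tert-butyldimethylsilyl)oxy]pent-3-ynal | O=CCC#CCO[Si](C)(C)C(C)(C)C | intermediate
6 | cis-but-2-ene | C/C=C\C | starting material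
7 | (Z)-but-2-enylpotassium | C/C=C\C[K] | intermediate (not isolated)
8 | (Z)-crotyldiisopinocampheylborane, both isopinocampheyl groups from (+)-α-pinene | C/C=C\CB([C@@H]1C[C@@H]2C[C@H]([C@H]1C)C2(C)C)[C@@H]1C[C@@H]2C[C@H]([C@H]1C)C2(C)C | intermediate (not isolated)
9 | (3R,4R)-8-[(tert-butyldimethylsilyl)oxy]-3-methyloct-1-en-6-yn-4-ol | C=C[C@@H](C)[C@H](O)CC#CCO[Si](C)(C)C(C)(C)C | intermediate
10 | (3R,4R)-8-[(tert-butyldimethylsilyl)oxy]-3-methyl-4-[(triethylsilyl)oxy]oct-1-en-6-yne | C=C[C@@H](C)[C@H](O[Si](CC)(CC)CC)CC#CCO[Si](C)(C)C(C)(C)C | intermediate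
11 | ozonide of 10 (3-substituted 1,2,4-trioxolane, both epimers at the ring carbon; C4 and C5 as in 10) | O1COC(O1)[C@@H](C)[C@H](O[Si](CC)(CC)CC)CC#CCO[Si](C)(C)C(C)(C)C | intermediate (not isolated)
12 | (2S,3R)-7-[(tert-butyldimethylsilyl)oxy]-2-methyl-3-[(triethylsilyl)oxy]hept-5-ynal | O=C[C@@H](C)[C@H](O[Si](CC)(CC)CC)CC#CCO[Si](C)(C)C(C)(C)C | intermediate
13 | ethyl (triphenylphosphoranylidene)acetate | CCOC(=O)C=P(c1ccccc1)(c1ccccc1)c1ccccc1 | starting material
14 | ethyl bromo(triphenylphosphoranylidene)acetate | CCOC(=O)C(Br)=P(c1ccccc1)(c1ccccc1)c1ccccc1 | intermediate (not isolated)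
15 | ethyl (2Z,4R,5R)-2-bromo-9-[(tert-butyldimethylsilyl)oxy]-4-methyl-5-[(triethylsilyl)oxy]non-2-en-7-ynoate | CCOC(=O)/C(Br)=C/[C@@H](C)[C@H](O[Si](CC)(CC)CC)CC#CCO[Si](C)(C)C(C)(C)C | intermediate
16 | ethyl (3R,4R,6E)-6-{1-[(tert-butyldimethylsilyl)oxy]propan-2-ylidene}-3-methyl-4-[(triethylsilyl)oxy]cyclohex-1-ene-1-carboxylate | CCOC(=O)C1=C[C@@H](C)[C@H](O[Si](CC)(CC)CC)C/C1=C(/C)CO[Si](C)(C)C(C)(C)C | intermediate
17 | [(3R,4R,6E)-6-{1-[(tert-butyldimethylsilyl)oxy]propan-2-ylidene}-3-methyl-4-[(triethylsilyl)oxy]cyclohex-1-en-1-yl]methanol | OCC1=C[C@@H](C)[C@H](O[Si](CC)(CC)CC)C/C1=C(/C)CO[Si](C)(C)C(C)(C)C | intermediate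
18 | (3R,4R,6E)-6-{1-[(tert-butyldimethylsilyl)oxy]propan-2-ylidene}-3-methyl-4-[(triethylsilyl)oxy]cyclohex-1-ene-1-carbaldehyde (ring B dienal, key precursor) | O=CC1=C[C@@H](C)[C@H](O[Si](CC)(CC)CC)C/C1=C(/C)CO[Si](C)(C)C(C)(C)C | intermediate
19 | methyl 3-oxopentanoate | CCC(=O)CC(=O)OC | starting material
20 | sodium 3-oxopentanoate | CCC(=O)CC(=O)[O-].[Na+] | intermediate (not isolated)
21 | 3-oxopentanoic acid | CCC(=O)CC(=O)O | intermediate
22 | 2-[(1R,2R,3E,5R,6R)-3-{1-[(tert-butyldimethylsilyl)oxy]propan-2-ylidene}-2-formyl-6-methyl-5-[(triethylsilyl)oxy]cyclohexyl]-3-oxopentanoic acid (both epimers at the acid α-carbon) | CCC(=O)C(C(=O)O)[C@@H]1[C@@H](C)[C@H](O[Si](CC)(CC)CC)C/C(=C(/C)CO[Si](C)(C)C(C)(C)C)[C@@H]1C=O | intermediate (not isolated)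
23 | (1R,2R,3R,4R,6E)-6-{1-[(tert-butyldimethylsilyl)oxy]propan-2-ylidene}-3-methyl-2-(2-oxobutyl)-4-[(triethylsilyl)oxy]cyclohexane-1-carbaldehyde | CCC(=O)C[C@@H]1[C@@H](C)[C@H](O[Si](CC)(CC)CC)C/C(=C(/C)CO[Si](C)(C)C(C)(C)C)[C@@H]1C=O | intermediate (not isolated)
24 | (4aS,5E,7R,8R,8aS)-5-{1-[(tert-butyldimethylsilyl)oxy]propan-2-ylidene}-3,8-dimethyl-7-[(triethylsilyl)oxy]-4a,5,6,7,8,8a-hexahydronaphthalen-2(1H)-one (cis-decalin C1 enone, key product) | O=C1C[C@@H]2[C@@H](C)[C@H](O[Si](CC)(CC)CC)C/C(=C(/C)CO[Si](C)(C)C(C)(C)C)[C@@H]2C=C1C | intermediate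
25 | (4aS,5E,7R,8R,8aS)-5-{1-[(tert-butyldimethylsilyl)oxy]propan-2-ylidene}-7-hydroxy-3,8-dimethyl-4a,5,6,7,8,8a-hexahydronaphthalen-2(1H)-one | O=C1C[C@@H]2[C@@H](C)[C@H](O)C/C(=C(/C)CO[Si](C)(C)C(C)(C)C)[C@@H]2C=C1C | intermediate
26 | (2R,4aS,5E,7R,8R,8aS)-5-{1-[(tert-butyldimethylsilyl)oxy]propan-2-ylidene}-3,8-dimethyl-1,2,4a,5,6,7,8,8a-octahydronaphthalene-2,7-diol | O[C@@H]1C[C@@H]2[C@@H](C)[C@H](O)C/C(=C(/C)CO[Si](C)(C)C(C)(C)C)[C@@H]2C=C1C | intermediate
27 | (2R,4aS,5E,7R,8R,8aS)-5-{1-[(tert-butyldimethylsilyl)oxy]propan-2-ylidene}-3,8-dimethyl-1,2,4a,5,6,7,8,8a-octahydronaphthalene-2,7-diyl diacetate | CC(=O)O[C@@H]1C[C@@H]2[C@@H](C)[C@H](OC(C)=O)C/C(=C(/C)CO[Si](C)(C)C(C)(C)C)[C@@H]2C=C1C | intermediate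
28 | (2R,4aS,5E,7R,8R,8aS)-5-(1-hydroxypropan-2-ylidene)-3,8-dimethyl-1,2,4a,5,6,7,8,8a-octahydronaphthalene-2,7-diyl diacetate | CC(=O)O[C@@H]1C[C@@H]2[C@@H](C)[C@H](OC(C)=O)C/C(=C(/C)CO)[C@@H]2C=C1C | intermediate
29 | (2R,4aS,5E,7R,8R,8aS)-5-[1-(formyloxy)propan-2-ylidene]-3,8-dimethyl-1,2,4a,5,6,7,8,8a-octahydronaphthalene-2,7-diyl diacetate | CC(=O)O[C@@H]1C[C@@H]2[C@@H](C)[C@H](OC(C)=O)C/C(=C(/C)COC=O)[C@@H]2C=C1C | target

Total step count: 16. Longest linear sequence: 15 steps (steps 1–9 and 11–16; step 10 supplies the keto acid).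

Steps most likely to fail

Step 11 (annulation). The keto acid may condense at C9 (1,2-attack) instead of adding to the hindered C3, iminium formation at the α-branched enal may be slow, γ-deprotonation of the iminium ion (dienamine formation) may erode the C4 configuration, and the facial bias at C3 may be low. The fallback sets out from 18 and returns at 24. It is a stepwise, enolate-based Robinson-type sequence without amine. Methyl 3-oxopentanoate 19 is added to 18 with catalytic K2CO3 in MeCN at rt, where only the β-dicarbonyl is deprotonated and no dienamine can form, to give methyl 2-[(1R,2R,3E,5R,6R)-3-{1-[(tert-butyldimethylsilyl)oxy]propan-2-ylidene}-2-formyl-6-methyl-5-[(triethylsilyl)oxy]cyclohexyl]-3-oxopentanoate F1. NaOMe in MeOH then closes ring A by aldol condensation to methyl (4aS,5E,7R,8R,8aS)-5-{1-[(tert-butyldimethylsilyl)oxy]propan-2-ylidene}-3,8-dimethyl-2-oxo-7-[(triethylsilyl)oxy]-1,2,4a,5,6,7,8,8a-octahydronaphthalene-1-carboxylate F2. Krapcho dealkoxycarbonylation (LiCl, wet DMSO, 130 °C) gives 24.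

Step 7 (cascade ring closure). The methyl group may be transferred to palladium before the alkyne has inserted, which would give an open-chain methylated enoate, or the alkenylpalladium intermediate may isomerize or lose the neighbouring alkoxide and so erode the C7=C11 geometry. The fallback sets out from 10 and returns at 16; it uses C8 as an electrophile instead of as an organopalladium.
- Hydroboration–oxidation of the terminal alkene of 10 (9-BBN, THF; NaOH, H2O2) gives (3R,4R)-8-[(tert-butyldimethylsilyl)oxy]-3-methyl-4-[(triethylsilyl)oxy]oct-6-yn-1-ol F3.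
- Dess–Martin oxidation gives (3R,4R)-8-[(tert-butyldimethylsilyl)oxy]-3-methyl-4-[(triethylsilyl)oxy]oct-6-ynal F4.
- A nickel-catalysed alkylative ynal cyclization (Ni(cod)2, MeZnCl, THF, 0 °C) adds C8 and methyl syn across the alkyne and gives (2E,4R,5R)-2-{1-[(tert-butyldimethylsilyl)oxy]propan-2-ylidene}-5-methyl-4-[(triethylsilyl)oxy]cyclohexan-1-ol F5 with the required alkene geometry.
- Dess–Martin oxidation gives (2E,4R,5R)-2-{1-[(tert-butyldimethylsilyl)oxy]propan-2-ylidene}-5-methyl-4-[(triethylsilyl)oxy]cyclohexan-1-one F6.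
- Kinetic enolization towards C3 and triflation (LiN(SiMe3)2, PhNTf2, THF, −78 °C) give (3R,4R,6E)-6-{1-[(tert-butyldimethylsilyl)oxy]propan-2-ylidene}-3-methyl-4-[(triethylsilyl)oxy]cyclohex-1-en-1-yl trifluoromethanesulfonate F7.
- Ethoxycarbonylation (Pd(OAc)2, PPh3, CO, EtOH, Et3N, DMF, 50 °C) leads back to 16.

Step 13 (C1 reduction). Hydride delivery from the concave face, or competing conjugate reduction, would give the wrong C1 epimer or a saturated ketone. The fallback sets out from 25 and returns at 26 and replaces substrate control by reagent control. It is a Corey–Bakshi–Shibata reduction with (S)-2-methyl-CBS-oxazaborolidine and catecholborane in toluene at −78 °C, in which the C10 alkenyl arm acts as the large group so that the (R)-carbinol should form. No new compound is involved.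

Further compounds
F1 | step 11 | methyl 2-[(1R,2R,3E,5R,6R)-3-{1-[(tert-butyldimethylsilyl)oxy]propan-2-ylidene}-2-formyl-6-methyl-5-[(triethylsilyl)oxy]cyclohexyl]-3-oxopentanoate (both epimers at the ester α-carbon) | CCC(=O)C(C(=O)OC)[C@@H]1[C@@H](C)[C@H](O[Si](CC)(CC)CC)C/C(=C(/C)CO[Si](C)(C)C(C)(C)C)[C@@H]1C=O
F2 | step 11 | methyl (4aS,5E,7R,8R,8aS)-5-{1-[(tert-butyldimethylsilyl)oxy]propan-2-ylidene}-3,8-dimethyl-2-oxo-7-[(triethylsilyl)oxy]-1,2,4a,5,6,7,8,8a-octahydronaphthalene-1-carboxylate (both epimers at C1 of the naphthalene numbering) | O=C1C(C(=O)OC)[C@@H]2[C@@H](C)[C@H](O[Si](CC)(CC)CC)C/C(=C(/C)CO[Si](C)(C)C(C)(C)C)[C@@H]2C=C1C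
F3 | step 7 | (3R,4R)-8-[(tert-butyldimethylsilyl)oxy]-3-methyl-4-[(triethylsilyl)oxy]oct-6-yn-1-ol | OCC[C@@H](C)[C@H](O[Si](CC)(CC)CC)CC#CCO[Si](C)(C)C(C)(C)C
F4 | step 7 | (3R,4R)-8-[(tert-butyldimethylsilyl)oxy]-3-methyl-4-[(triethylsilyl)oxy]oct-6-ynal | O=CC[C@@H](C)[C@H](O[Si](CC)(CC)CC)CC#CCO[Si](C)(C)C(C)(C)C
F5 | step 7 | (2E,4R,5R)-2-{1-[(tert-butyldimethylsilyl)oxy]propan-2-ylidene}-5-methyl-4-[(triethylsilyl)oxy]cyclohexan-1-ol (both carbinol epimers) | OC1C[C@@H](C)[C@H](O[Si](CC)(CC)CC)C/C1=C(/C)CO[Si](C)(C)C(C)(C)C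
F6 | step 7 | (2E,4R,5R)-2-{1-[(tert-butyldimethylsilyl)oxy]propan-2-ylidene}-5-methyl-4-[(triethylsilyl)oxy]cyclohexan-1-one | O=C1C[C@@H](C)[C@H](O[Si](CC)(CC)CC)C/C1=C(/C)CO[Si](C)(C)C(C)(C)C
F7 | step 7 | (3R,4R,6E)-6-{1-[(tert-butyldimethylsilyl)oxy]propan-2-ylidene}-3-methyl-4-[(triethylsilyl)oxy]cyclohex-1-en-1-yl trifluoromethanesulfonate | FC(F)(F)S(=O)(=O)OC1=C[C@@H](C)[C@H](O[Si](CC)(CC)CC)C/C1=C(/C)CO[Si](C)(C)C(C)(C)C
F0 | step 13 | none | none
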